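(The runs were computed with constants of no real substance, noise included.)

Follow one substrate molecule through the flask and count the survivors of each hand apart.

in all of them: free catalyst 1 mol%; racemization catalyst 0.082 mol%

| flask | left-handed substrate | right-handed substrate | solid reagent | remark | time |
|---|---|---|---|---|---|
| Saturday's | 21 mM | 21 mM | 2 equiv | run made earlier |  |
| Monday's | 33 mM | 33 mM | 2 equiv | run made earlier |  |
| Thursday's | 15 mM | 15 mM | 4 equiv | run made earlier |  |
| flask | 15 mM | 15 mM | 2.00 equiv |  | 2.5 d |

- Saturday's (time / d: left-handed product / %, right-handed product / %): 0.208: 2, 0; 0.333: 5, 1; 0.500: 2, 1; 0.625: 8, 4; 1.04: 12, 7; 1.67: 18, 10; 2.50: 25, 8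
- Monday's (time / d: left-handed product / %, right-handed product / %): 0.333: 1, 0; 0.625: 11, 4; 1.04: 14, 3; 1.25: 13, 9; 1.67: 23, 8; 2.00: 22, 10; 2.50: 28, 10
- Thursday's (time / d: left-handed product / %, right-handed product / %): 0.208: 0, 0; 0.417: 2, 2; 0.625: 6, 2; 1.25: 14, 9; 2.50: 24, 12

(each reading ± 2 percentage points)

- free catalyst is single-handed; left-handed substrate and right-handed substrate are mirror images of each other, charged as a racemate, each of them at the stated concentration
- as a solid, counted per litre of solution: solid reagent
- steps thought possible: partner + free catalyst + left-handed substrate -> free catalyst + left-handed product; partner + free catalyst + right-handed substrate -> free catalyst + right-handed product; left-handed substrate + racemization catalyst <-> right-handed substrate + racemization catalyst; solid reagent <-> partner; partner + racemization catalyst -> spent catalyst; racemization catalyst <-> dormant form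
- at the start none of the solid reagent is in solution
- an excess is the difference of the two amounts in percent of their sum
- an excess is below zero if the other one leads

1. left-handed product and right-handed product together, in percent of the left-handed substrate and right-handed substrate charged together, at 2.5 d
2. excess of left-handed product over right-handed product in the product at 2.5 d
3. whether the exchange between left-handed substrate and right-handed substrate keeps pace with the reaction: how far the product's excess at 2.5 d gets from its value without exchange to its value with instant exchange (above 80 % keeps pace, below 20 % hardly takes part, else lags behind)

A left-handed substrate molecule meets a fork: partner and free catalyst make it product, or racemization catalyst turns it into the other hand. Without that turning each hand decays on its own pseudo-first-order clock, and both clocks share [partner] and [free catalyst], so the logarithms of what is left keep a fixed ratio. I read it from the last two readings of each run, where product stands clear of the scatter.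

mean left-handed product 21.8 %, mean right-handed product 9.83 %

s = 2.62

I called this s, the logarithm of the left-handed share left over that of the right-handed share left, the selectivity factor.

By hand, substrate concentration and solid enter both clocks alike, so they leave s and can shift only the pace. The runs show little shift: at 2.5 d the products together read 33.0 % at 21 mM, 38.0 % at 33 mM, and 36.0 % at 4 equiv. More free catalyst speeds both clocks by one factor and also leaves s. More exchange moves the excess from the no-exchange value towards the instant-exchange value.

For the flask I took the right-handed share left from the mean reading at 2.5 d:

right-handed left 80.0 %, left-handed left 55.7 %

y = 32.1 %; excess without exchange 37.8 %; with instant exchange 44.8 %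

The readings could not separate those limits, and I committed to the lower one as a choice they did not force.

The forecast gave 32 %, an excess of 40 %, and lags behind: “The ratio doesn't clearly fall with conversion, so some exchange occurs.” Its excess stood above mine, and on exchange we parted.

    partner + free catalyst + left-handed substrate → free catalyst + left-handed product (k = 85900 M⁻² h⁻¹)
    partner + free catalyst + right-handed substrate → free catalyst + right-handed product (k = 32600 M⁻² h⁻¹)
    left-handed substrate + racemization catalyst ⇌ right-handed substrate + racemization catalyst, rate k3*[racemization catalyst]*[left-handed substrate] forward; the back reaction follows from the equilibrium constant (k = 3210 M⁻¹ h⁻¹)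
    solid reagent ⇌ partner, rate k4*(cs4 - [partner]) while solid is left; crystals form when [partner] > cs4 (solubility = 0.860 mM, k = 1.15 h⁻¹)
    partner + racemization catalyst → spent catalyst (k = 3.11 M⁻¹ h⁻¹)
    racemization catalyst ⇌ dormant form (K = 147, k = 1.08 h⁻¹)

The flask gave 30.7 % and an excess of 38.4 %, and the exchange hardly takes part, getting 1.2 % of the way. At 2.50 d left-handed substrate has a half-life of 3.0 d by reaction against 109 d by exchange, with racemization catalyst at 0.673 %, dormant form at 99.1 % and spent catalyst at 0.202 % of the racemization catalyst charged. The chance of turning hand at that fork is 2.68 %. With s, the flask's 81 % of right-handed substrate left gives 57.6 % of left-handed substrate, and 58 % stands. The neighbour with 4 mol% of free catalyst keeps 51 % of right-handed substrate, which gives 17.3 % against 18 % of left-handed substrate left.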